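## Compound numbers

1 racemic (E)-pent-3-en-2-ol; 2 its R acetate; 3 the R alcohol; 4 4-bromo-2-methoxyphenol; 5 the S aryl pentenyl ether (precursor of the key step); 6 ortho-dienone; 7 rearranged phenol (product of the key step); 8 its silyl ether; 9 ozonide; 10 aldehyde; 11 4-bromo-1,2-dimethoxybenzene; 12 its Grignard reagent; 13 C7-epimeric alcohols; 14 ketone; 15 (7S,8S) bromo alcohol; 16 allyltributylstannane; 17 silyl ether of the target; 18 target. Full names and SMILES are in the list after the steps.

## Analysis of the target

The target 18 is an open-chain 8,5′-neolignan: two benzene rings joined by the two-carbon bridge C7–C8, with the C9 methyl group on C8. Ring A is a 3,4-dimethoxyphenyl group on the carbinol carbon C7. Ring B is a tetrasubstituted phenol whose oxygen is flanked by a methoxy group on one ortho carbon and by C8 on the other, with an allyl group para to the hydroxyl. The only stereocentres are C7 (S, secondary benzylic alcohol) and C8 (S, benzylic methine); they are adjacent and erythro, which is the relationship expected when hydride adds to the C7 ketone under Felkin–Anh control from C8. Three groups are sensitive. The electron-rich phenol is easily oxidised. The terminal allyl group does not survive ozonolysis or hydroboration and can slip into conjugation. The benzylic alcohol on ring A ionises under acid and is then trapped by the neighbouring phenol as a dihydrobenzofuran. C8 is epimerisable whenever C7 is a carbonyl carbon. The difficulty is to attach a stereodefined secondary carbon to the crowded ortho position of ring B and then to set C7 relative to it without any chelating handle. The route rests on one feature: C8 is bonded to the ring B carbon directly ortho to the phenolic oxygen, so this bond can be delivered from that oxygen through a six-membered transition state, carrying the chirality of an allylic C–O bond over to C8.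

## Retrosynthetic reasoning

18 ⇒ 17. The phenol is unmasked last. A silyl ether is chosen because it can be removed without acid; acid would ionise the C7 alcohol and close the dihydrobenzofuran.

17 ⇒ 15 + 16. The allyl–ring B bond is cut next. The allyl group cannot be present earlier because an alkene has to be cleaved oxidatively on the way to C7. A bromine atom stands in for it from the start and is exchanged for allyl from 16 by palladium-catalysed coupling under neutral conditions that tolerate the free C7 alcohol.

15 ⇒ 14 ⇒ 13. The C7–H bond is cut: the alcohol comes from ketone 14 by addition of a bulky hydride. Felkin–Anh attack, with ring B as the large group on C8, should give the 7S,8S (erythro) isomer. Direct addition of the ring A nucleophile to the aldehyde would follow the same model but place the aryl group, not hydrogen, on that trajectory, and so would favour the C7 epimer. The oxidation/reduction detour through the epimer mixture 13 is therefore accepted.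

13 ⇒ 10 + 12 (from 11). The C7–ring A bond is cut at the carbonyl stage, which gives aldehyde 10 and the aryl Grignard reagent 12, made in the flask from commercial 11. The forward step has to add to the carbonyl group faster than it enolises the α-aryl aldehyde.

10 ⇒ 8 (through 9) ⇒ 7. The aldehyde carbon C7 is traced back to an alkene carbon: ozonolysis of a propenyl-type side chain on C8 through ozonide 9. The phenol has to be silylated first (8 from 7), because a free phenol would be attacked by ozone, would form a lactol with the aldehyde and would quench 12.

7 ⇒ 5 (through 6). This is the strategic cut. The C8–aryl bond of 7 is traced back to the ether C–O bond of 5 by an aromatic Claisen rearrangement. The pent-3-en-2-yl group is the right carrier for three reasons: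
- its far alkene carbon becomes C8 and already carries the C9 methyl group;
- the alkene that is left over is the handle for C7;
- its carbinol stereocentre is converted into the C8 stereocentre by the chair transition state.

Bromine blocks the para carbon and methoxy the second ortho carbon, so only one site can take the chain.

5 ⇒ 3 + 4. The ether C–O bond is cut. Mitsunobu coupling of the commercial phenol 4 with the R alcohol 3 should give the S ether by inversion.

3 ⇒ 2 ⇒ 1. The R alcohol comes from the racemate 1 by lipase-catalysed acylation, which picks out the R enantiomer as acetate 2, and methanolysis. The precursor of the key step is thus three routine steps from commercial material.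

## Alternatives that were turned down

Alternative 1: Ring B is disconnected completely, into a C3 fragment carrying the allyl group and a ketone carrying the finished C7/C8 unit. In the forward direction an alkoxide base condenses both α-carbons of the methoxymethyl ketone A2 with the two ends of the 2-allyl vinamidinium salt A3. This forms the two ring bonds next to the future C–OMe and C–C8 carbons and gives the C7 silyl ether A1 after loss of two equivalents of amine.
- For: every substituent of ring B is placed without any question of arene regiochemistry. The allyl group arrives with A3, so no late coupling is needed and no ozonolysis conflict arises. The route is convergent. On these points it is stronger than the chosen route.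
- Against: A2 needs its own multistep asymmetric synthesis of both stereocentres. The annulation must enolise an unsymmetrical ketone at a hindered methylene next to the branched C8. 2-Alkyl vinamidinium salts are poor electrophiles, and the allylic CH2 of A3 is acidic enough to isomerise under the base.
- Comparison: the chosen route puts its risk into a unimolecular, stereospecific step on a three-step precursor instead of a late intermolecular double condensation of two valuable fragments.

Alternative 2: The C8–CH3 bond is disconnected. The sodium enolate of the ring B arylacetyl imide A5, which carries a benzyl-substituted oxazolidinone auxiliary, is methylated on the face away from the benzyl group to give A4.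
- For: this is the most predictable way to set C8. The diastereomers can be separated, so the stereochemical purity can be upgraded. The allyl group can be carried from the start because no alkene has to be cleaved. On all three points it is stronger than the chosen route.
- Against: A5 has no short access, since an acetic acid chain must be placed ortho to the oxygen of a ring that already bears the allyl group. The auxiliary is stoichiometric and must be attached and removed. After its removal the same sequence of aryl addition and Felkin reduction is still needed. The route is clearly longer.
- Comparison: the chosen route makes the C8–aryl bond and the C8 stereocentre in one operation from a commercial bromophenol and a resolved C5 alcohol. The price is that it depends on complete chirality transfer.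

Alternative 3: The C7–O and C8–H bonds are disconnected together. A terpene-derived chiral monoalkylborane adds to the E alkene A7, with boron at C7 and hydrogen at C8 on the same face, and oxidation with retention gives A6.
- For: both stereocentres are set in one step. The erythro relationship is guaranteed by syn addition to the E alkene. No epimerisable carbonyl intermediate appears. This is stronger than the chosen route in step economy for the stereocentres.
- Against: the absolute sense depends on a stoichiometric reagent distinguishing the faces of a trisubstituted alkene whose ring B is twisted out of plane by its two ortho substituents. A7 must be made as the pure E isomer. A6 carries no allyl group, because a terminal alkene would be hydroborated first. Putting the allyl group in afterwards means functionalising ring B para to oxygen in the presence of the equally electron-rich ring A and the free C7 alcohol.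
- Comparison: in the chosen route the configuration at C8 follows from the mechanism, not from reagent discrimination, and the para position is settled by the bromine atom of the starting material.

Key step: step 4

Assumption: commercial (E)-pent-3-en-2-ol 1 is the racemate with essentially pure E geometry; any Z isomer would pass through the rearrangement with the opposite sense of chirality transfer.

## Route

Step 1
Reactants: 1 racemic (E)-pent-3-en-2-ol
Product: 2 (2R,3E)-pent-3-en-2-yl acetate
Conditions: Candida antarctica lipase B (immobilised), vinyl acetate, pentane, rt, stopped short of half conversion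
Reagents that add atoms: vinyl acetate, C=COC(C)=O
Why: Lipase-catalysed kinetic resolution by irreversible transesterification; the enzyme acylates the enantiomer whose larger (propenyl) and smaller (methyl) groups fit its two pockets, here the R alcohol, and the S half of 1 stays as free alcohol and is separated. Stopping before half conversion should keep the ester enantiomerically pure.

Step 2
Reactants: 2 (2R,3E)-pent-3-en-2-yl acetate
Product: 3 (2R,3E)-pent-3-en-2-ol
Conditions: K2CO3 (cat.), MeOH, rt; fractional distillation
Reagents that add atoms: none
Why: Base-catalysed methanolysis (transesterification) takes place at the acyl carbon, so the C–O bond at the stereocentre is never broken and the R configuration and the E alkene are kept.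

Step 3
Reactants: 3 (2R,3E)-pent-3-en-2-ol; 4 4-bromo-2-methoxyphenol
Product: 5 4-bromo-2-methoxy-1-{[(2S,3E)-pent-3-en-2-yl]oxy}benzene
Conditions: PPh3, diisopropyl azodicarboxylate, toluene, 0 °C → rt
Reagents that add atoms: none
Why: Mitsunobu etherification: the alcohol is activated as its alkoxyphosphonium ion and displaced by the phenoxide of 4 in an SN2 step with inversion, R → S. Toluene and low temperature are chosen so that the allylic phosphonium ion does not ionise.

Step 4
Reactants: 5 4-bromo-2-methoxy-1-{[(2S,3E)-pent-3-en-2-yl]oxy}benzene
Product: 7 4-bromo-2-methoxy-6-[(2R,3E)-pent-3-en-2-yl]phenol, via ortho-dienone 6 (not isolated)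
Conditions: Eu(fod)3 (10 mol %), CHCl3, 50 °C
Reagents that add atoms: none
Why: The ether undergoes a concerted, suprafacial [3,3]-sigmatropic shift (aromatic Claisen rearrangement): the O–C2 bond of the pentenyl group breaks while its C4 bonds to the free ortho carbon of the ring, giving dienone 6, which enolises at once to phenol 7; no ring is closed. The closest known reaction type is the aromatic Claisen rearrangement of enantioenriched aryl 1,3-dimethylallyl ethers, run thermally or with Eu(fod)3 (fod = 6,6,7,7,8,8,8-heptafluoro-2,2-dimethyloctane-3,5-dionate), which transfers chirality from the carbinol carbon to the new benzylic carbon. The new stereocentre C8 is controlled by the carbinol stereocentre of 5 through a chair transition state with the carbinol methyl group pseudo-equatorial: the ring carbon bonds to the face of the allyl unit from which oxygen leaves, so the S ether gives the R benzylic centre (S in the target, once its neighbour is the carbinol carbon) and a new E alkene. The chair with that methyl group axial would give the opposite configuration together with a Z alkene and is disfavoured by the clash of the axial methyl group with the ring; the E geometry of the starting alkene is just as necessary, since a Z alkene would invert the outcome. Site selectivity is secured by the substrate: bromine occupies the para carbon, so no relay to that position can drain the dienone, and methoxy occupies the other ortho carbon, where attack gives a dienone that cannot enolise and only reverts. The step must stay concerted: the oxophilic trivalent europium centre, held by the two adjacent ether oxygens, should lower the barrier enough for 50 °C without ionising the secondary allylic C–O bond, and the low temperature keeps the ether from fragmenting and the product phenol from transferring hydrogen reversibly to its own alkene.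

Step 5
Reactants: 7 4-bromo-2-methoxy-6-[(2R,3E)-pent-3-en-2-yl]phenol
Product: 8 {4-bromo-2-methoxy-6-[(2R,3E)-pent-3-en-2-yl]phenoxy}(tert-butyl)dimethylsilane
Conditions: TBSCl, imidazole, DMF, rt → 40 °C
Reagents that add atoms: tert-butyldimethylsilyl chloride, CC(C)(C)[Si](C)(C)Cl
Why: Silylation of the phenol through the N-silylimidazolium species; the acidic, if flanked, phenol reacts under these standard conditions. The silyl ether shields the ring from ozone, prevents lactol formation with the coming aldehyde and keeps the phenol from quenching the Grignard reagent.

Step 6
Reactants: 8 {4-bromo-2-methoxy-6-[(2R,3E)-pent-3-en-2-yl]phenoxy}(tert-butyl)dimethylsilane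
Product: 10 (2S)-2-[5-bromo-2-(tert-butyldimethylsilyloxy)-3-methoxyphenyl]propanal, via secondary ozonide 9 (not isolated)
Conditions: O3, CH2Cl2, −78 °C, until 8 is consumed; then PPh3, −78 °C → rt; crude aldehyde used at once
Reagents that add atoms: ozone, [O-][O+]=O
Why: Ozonolysis: cycloaddition, cycloreversion and recombination give the ozonide, which PPh3 reduces to the aldehyde; the disubstituted alkene reacts far faster with ozone than the brominated, silylated arene. The neutral reductive work-up leaves the α-aryl stereocentre untouched (its descriptor changes from R to S only because the neighbouring carbon now outranks the ring).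

Step 7
Reactants: 10 (2S)-2-[5-bromo-2-(tert-butyldimethylsilyloxy)-3-methoxyphenyl]propanal; 11 4-bromo-1,2-dimethoxybenzene
Product: 13 (1RS,2S)-2-[5-bromo-2-(tert-butyldimethylsilyloxy)-3-methoxyphenyl]-1-(3,4-dimethoxyphenyl)propan-1-ol, via 3,4-dimethoxyphenylmagnesium bromide 12 (not isolated)
Conditions: 11, Mg, THF, 40 °C; then 10, THF, −78 °C; then H2O
Reagents that add atoms: none
Why: Grignard addition of the aryl nucleophile to the aldehyde; at −78 °C carbonyl addition should outrun enolisation of the α-aryl aldehyde, and neither the ring B bromide nor the aryl silyl ether reacts with an aryl Grignard reagent at this temperature. The C7 epimer ratio is of no consequence, because both epimers are oxidised to one ketone in step 8.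

Step 8
Reactants: 13 (1RS,2S)-2-[5-bromo-2-(tert-butyldimethylsilyloxy)-3-methoxyphenyl]-1-(3,4-dimethoxyphenyl)propan-1-ol
Product: 14 (2S)-2-[5-bromo-2-(tert-butyldimethylsilyloxy)-3-methoxyphenyl]-1-(3,4-dimethoxyphenyl)propan-1-one
Conditions: Dess–Martin periodinane, CH2Cl2, 0 °C → rt
Reagents that add atoms: none
Why: Dess–Martin oxidation of the secondary benzylic alcohol by ligand exchange at iodine and loss of the carbinol hydrogen; the medium contains no base, so the C8 stereocentre next to the new ketone should not enolise.

Step 9
Reactants: 14 (2S)-2-[5-bromo-2-(tert-butyldimethylsilyloxy)-3-methoxyphenyl]-1-(3,4-dimethoxyphenyl)propan-1-one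
Product: 15 (1S,2S)-2-[5-bromo-2-(tert-butyldimethylsilyloxy)-3-methoxyphenyl]-1-(3,4-dimethoxyphenyl)propan-1-ol
Conditions: LiBH(s-Bu)3, THF, −78 °C; then H2O
Reagents that add atoms: none
Why: Substrate-controlled hydride reduction following the Felkin–Anh model: ring B on C8 stands perpendicular to the carbonyl group and anti to the incoming hydride, which passes the C8 hydrogen and not the methyl group, and this sets C7 as S next to 8S. The bulk of the tri-sec-butylborohydride sharpens this preference, and the low temperature keeps it from acting as a base at C8.

Step 10
Reactants: 15 (1S,2S)-2-[5-bromo-2-(tert-butyldimethylsilyloxy)-3-methoxyphenyl]-1-(3,4-dimethoxyphenyl)propan-1-ol; 16 allyltributylstannane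
Product: 17 (1S,2S)-2-[5-allyl-2-(tert-butyldimethylsilyloxy)-3-methoxyphenyl]-1-(3,4-dimethoxyphenyl)propan-1-ol
Conditions: Pd(PPh3)4 (5 mol %), toluene, 100 °C
Reagents that add atoms: none
Why: Stille coupling: zerovalent palladium inserts into the aryl–bromine bond, the allyl group is transferred from tin and reductive elimination forms the aryl–allyl bond. The conditions are neutral and free of fluoride, so the free C7 alcohol, the silyl ether and both stereocentres are not affected.

Step 11
Reactants: 17 (1S,2S)-2-[5-allyl-2-(tert-butyldimethylsilyloxy)-3-methoxyphenyl]-1-(3,4-dimethoxyphenyl)propan-1-ol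
Product: 18 4-allyl-2-[(1S,2S)-1-(3,4-dimethoxyphenyl)-1-hydroxypropan-2-yl]-6-methoxyphenol
Conditions: Bu4NF, AcOH, THF, 0 °C
Reagents that add atoms: none
Why: Fluoride-induced desilylation of the aryl silyl ether, driven by the strong Si–F bond and the good phenoxide leaving group. Acetic acid buffers the phenoxide, and no strong acid is present that could ionise the C7 alcohol.

## Compound list

1 | racemic (E)-pent-3-en-2-ol | C/C=C/C(C)O | starting material
2 | (2R,3E)-pent-3-en-2-yl acetate | CC(=O)O[C@H](C)/C=C/C | intermediate
3 | (2R,3E)-pent-3-en-2-ol | O[C@H](C)/C=C/C | intermediate
4 | 4-bromo-2-methoxyphenol | COc1cc(Br)ccc1O | starting material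
5 | 4-bromo-2-methoxy-1-{[(2S,3E)-pent-3-en-2-yl]oxy}benzene | COc1cc(Br)ccc1O[C@@H](C)/C=C/C | intermediate
6 | (6R)-4-bromo-2-methoxy-6-[(2R,3E)-pent-3-en-2-yl]cyclohexa-2,4-dien-1-one | COC1=CC(Br)=C[C@@H]([C@H](C)/C=C/C)C1=O | intermediate
7 | 4-bromo-2-methoxy-6-[(2R,3E)-pent-3-en-2-yl]phenol | COc1cc(Br)cc([C@H](C)/C=C/C)c1O | intermediate
8 | {4-bromo-2-methoxy-6-[(2R,3E)-pent-3-en-2-yl]phenoxy}(tert-butyl)dimethylsilane | COc1cc(Br)cc([C@H](C)/C=C/C)c1O[Si](C)(C)C(C)(C)C | intermediate
9 | 3-{(1S)-1-[5-bromo-2-(tert-butyldimethylsilyloxy)-3-methoxyphenyl]ethyl}-5-methyl-1,2,4-trioxolane (mixture at the two ring carbons) | COc1cc(Br)cc([C@H](C)C2OOC(C)O2)c1O[Si](C)(C)C(C)(C)C | intermediate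
10 | (2S)-2-[5-bromo-2-(tert-butyldimethylsilyloxy)-3-methoxyphenyl]propanal | COc1cc(Br)cc([C@H](C)C=O)c1O[Si](C)(C)C(C)(C)C | intermediate
11 | 4-bromo-1,2-dimethoxybenzene | COc1ccc(Br)cc1OC | starting material
12 | 3,4-dimethoxyphenylmagnesium bromide | COc1ccc([Mg]Br)cc1OC | intermediate
13 | (1RS,2S)-2-[5-bromo-2-(tert-butyldimethylsilyloxy)-3-methoxyphenyl]-1-(3,4-dimethoxyphenyl)propan-1-ol (both C1 epimers) | COc1cc(Br)cc([C@H](C)C(O)c2ccc(OC)c(OC)c2)c1O[Si](C)(C)C(C)(C)C | intermediate
14 | (2S)-2-[5-bromo-2-(tert-butyldimethylsilyloxy)-3-methoxyphenyl]-1-(3,4-dimethoxyphenyl)propan-1-one | COc1cc(Br)cc([C@H](C)C(=O)c2ccc(OC)c(OC)c2)c1O[Si](C)(C)C(C)(C)C | intermediate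
15 | (1S,2S)-2-[5-bromo-2-(tert-butyldimethylsilyloxy)-3-methoxyphenyl]-1-(3,4-dimethoxyphenyl)propan-1-ol | COc1cc(Br)cc([C@H](C)[C@H](O)c2ccc(OC)c(OC)c2)c1O[Si](C)(C)C(C)(C)C | intermediate
16 | allyltributylstannane | C=CC[Sn](CCCC)(CCCC)CCCC | starting material
17 | (1S,2S)-2-[5-allyl-2-(tert-butyldimethylsilyloxy)-3-methoxyphenyl]-1-(3,4-dimethoxyphenyl)propan-1-ol | C=CCc1cc(OC)c(O[Si](C)(C)C(C)(C)C)c([C@H](C)[C@H](O)c2ccc(OC)c(OC)c2)c1 | intermediate
18 | 4-allyl-2-[(1S,2S)-1-(3,4-dimethoxyphenyl)-1-hydroxypropan-2-yl]-6-methoxyphenol | C=CCc1cc(OC)c(O)c([C@H](C)[C@H](O)c2ccc(OC)c(OC)c2)c1 | target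

## Step count and risks

Total step count: 11. Longest linear sequence: 11 steps (1 → 18); 11 enters in step 7 and 16 in step 10.

Least certain steps:

**Step 4 (key step).** The most likely failure is partial loss of stereospecificity. The Lewis acid could ionise the secondary allylic C–O bond, so that the allyl fragment recombines without memory of the carbinol centre. If more heat were needed, the ether could fragment by elimination of the C5 chain, and hydrogen transfer from the product phenol to its alkene could scramble the side chain.

Fallback (sets out from 4 and 3, comes back at 8): the C8–aryl bond would be made between two molecules by copper-mediated anti-SN2′ arylation. Phenol 4 would be iodinated at the free carbon ortho to the hydroxyl group (N-iodosuccinimide, MeCN) to 4-bromo-2-iodo-6-methoxyphenol F1, and this would be silylated (TBSCl, imidazole) to (4-bromo-2-iodo-6-methoxyphenoxy)(tert-butyl)dimethylsilane F2. Alcohol 3 would be esterified with pyridine-2-carboxylic acid (DCC, DMAP) to (2R,3E)-pent-3-en-2-yl pyridine-2-carboxylate F3. Iodine–magnesium exchange on F2 (i-PrMgCl·LiCl, THF, −40 °C) leaves the bromide alone, and magnesium in place of lithium keeps the silyl group on oxygen. With CuBr·SMe2 and F3 the aryl copper species, guided by the chelating ester, should attack the γ-carbon anti to the leaving group. The R ester therefore gives the R benzylic centre and the E alkene of 8, and step 5 is no longer needed.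

**Step 3.** The allylic alkoxyphosphonium ion may ionise and be captured on either face, which would lower the enantiomeric purity of 5 and so of everything after it. Elimination of the activated alcohol would cost material.

Fallback (sets out from 1 and 4, comes back at 5): racemic 1 would be converted with methyl chloroformate and pyridine into rac-(E)-pent-3-en-2-yl methyl carbonate F4. Zerovalent palladium (from Pd2(dba)3·CHCl3) carrying a C2-symmetric 1,2-diaminocyclohexane bis(2-diphenylphosphinobenzamide) ligand ionises both enantiomers of F4 to the same 1,3-dimethylallyl complex, whose two ends are enantiotopic. The phenoxide of 4 attacks the end chosen by the ligand and gives 5 (CH2Cl2, rt; ionisation of the carbonate is much faster than insertion into the aryl bromide). The ligand enantiomer that leads to the S ether has to be fixed by comparison with material from step 3 on a chiral column. This variant also makes steps 1 and 2 unnecessary.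

**Step 7.** The basic Grignard reagent may enolise the α-aryl aldehyde, which would racemise C8 and lower conversion. The new magnesium alkoxide may also pull the silyl group over from the phenol oxygen, which would block the oxidation in step 8.

Fallback (sets out from 10, comes back at 14): aldehyde 10 would be oxidised under Pinnick conditions (NaClO2, NaH2PO4, 2-methylbut-2-ene, t-BuOH/H2O) to (2S)-2-[5-bromo-2-(tert-butyldimethylsilyloxy)-3-methoxyphenyl]propanoic acid F5. This would be coupled with N,O-dimethylhydroxylamine hydrochloride (EDC, i-Pr2NEt) to (2S)-2-[5-bromo-2-(tert-butyldimethylsilyloxy)-3-methoxyphenyl]-N-methoxy-N-methylpropanamide F6. Addition of 12 to this far less acidic amide gives a chelated tetrahedral intermediate that holds until work-up and then releases ketone 14 directly; no C7 alkoxide is formed, and 13 and step 8 are bypassed.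

**Step 9.** Facial selectivity may be insufficient, or the hydride may act as a base at C8 and epimerise it; either would give the C7 or C8 diastereomer.

Fallback (sets out from 14, comes back at 15; no new compound): the substrate-controlled reduction would be replaced by catalyst-controlled transfer hydrogenation with RuCl[(S,S)-TsDPEN](p-cymene) in HCO2H/Et3N. This catalyst recognises the aryl group of an aryl ketone and should deliver hydride to give the S carbinol, in the same sense as the Felkin preference, under conditions that contain no strong base.

**Step 10.** Palladium hydride species at 100 °C may move the allyl double bond into conjugation with ring B, and oxidative addition into the electron-rich aryl bromide may be slow.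

Fallback (sets out from 15, comes back at 17): the polarity of the coupling would be reversed. Miyaura borylation of 15 (bis(pinacolato)diboron, Pd(dppf)Cl2, KOAc, dioxane, 80 °C) would give (1S,2S)-2-[2-(tert-butyldimethylsilyloxy)-3-methoxy-5-(4,4,5,5-tetramethyl-1,3,2-dioxaborolan-2-yl)phenyl]-1-(3,4-dimethoxyphenyl)propan-1-ol F7. This would be coupled with allyl bromide (Pd(PPh3)4, K2CO3, THF/H2O, 60 °C), in which the aryl group is transferred from boron to an allylpalladium intermediate at lower temperature. Should the base remove the silyl group here, the product would be 18 itself.

## Further compounds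

F1 | step 4 | 4-bromo-2-iodo-6-methoxyphenol | COc1cc(Br)cc(I)c1O
F2 | step 4 | (4-bromo-2-iodo-6-methoxyphenoxy)(tert-butyl)dimethylsilane | COc1cc(Br)cc(I)c1O[Si](C)(C)C(C)(C)C
F3 | step 4 | (2R,3E)-pent-3-en-2-yl pyridine-2-carboxylate | O=C(O[C@H](C)/C=C/C)c1ccccn1
F4 | step 3 | rac-(E)-pent-3-en-2-yl methyl carbonate | COC(=O)OC(C)/C=C/C
F5 | step 7 | (2S)-2-[5-bromo-2-(tert-butyldimethylsilyloxy)-3-methoxyphenyl]propanoic acid | COc1cc(Br)cc([C@H](C)C(=O)O)c1O[Si](C)(C)C(C)(C)C
F6 | step 7 | (2S)-2-[5-bromo-2-(tert-butyldimethylsilyloxy)-3-methoxyphenyl]-N-methoxy-N-methylpropanamide | COc1cc(Br)cc([C@H](C)C(=O)N(C)OC)c1O[Si](C)(C)C(C)(C)C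
F0 | step 9 | none | none
F7 | step 10 | (1S,2S)-2-[2-(tert-butyldimethylsilyloxy)-3-methoxy-5-(4,4,5,5-tetramethyl-1,3,2-dioxaborolan-2-yl)phenyl]-1-(3,4-dimethoxyphenyl)propan-1-ol | COc1cc(B2OC(C)(C)C(C)(C)O2)cc([C@H](C)[C@H](O)c2ccc(OC)c(OC)c2)c1O[Si](C)(C)C(C)(C)C
A1 | alternative 1 | 4-allyl-2-[(1S,2S)-1-(tert-butyldimethylsilyloxy)-1-(3,4-dimethoxyphenyl)propan-2-yl]-6-methoxyphenol | C=CCc1cc(OC)c(O)c([C@H](C)[C@H](O[Si](C)(C)C(C)(C)C)c2ccc(OC)c(OC)c2)c1
A2 | alternative 1 | (4S,5S)-5-(tert-butyldimethylsilyloxy)-5-(3,4-dimethoxyphenyl)-1-methoxy-4-methylpentan-2-one | COCC(=O)C[C@H](C)[C@H](O[Si](C)(C)C(C)(C)C)c1ccc(OC)c(OC)c1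
A3 | alternative 1 | 2-allyl-1,3-bis(dimethylamino)trimethinium hexafluorophosphate | C=CCC(C=[N+](C)C)=CN(C)C.F[P-](F)(F)(F)(F)F
A4 | alternative 2 | (S)-3-{(S)-2-[5-allyl-2-(tert-butyldimethylsilyloxy)-3-methoxyphenyl]propanoyl}-4-benzyloxazolidin-2-one | C=CCc1cc(OC)c(O[Si](C)(C)C(C)(C)C)c([C@H](C)C(=O)N2[C@@H](Cc3ccccc3)COC2=O)c1
A5 | alternative 2 | (S)-3-{2-[5-allyl-2-(tert-butyldimethylsilyloxy)-3-methoxyphenyl]acetyl}-4-benzyloxazolidin-2-one | C=CCc1cc(OC)c(O[Si](C)(C)C(C)(C)C)c(CC(=O)N2[C@@H](Cc3ccccc3)COC2=O)c1
A6 | alternative 3 | (1S,2S)-2-[2-(tert-butyldimethylsilyloxy)-3-methoxyphenyl]-1-(3,4-dimethoxyphenyl)propan-1-ol | COc1cccc([C@H](C)[C@H](O)c2ccc(OC)c(OC)c2)c1O[Si](C)(C)C(C)(C)C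
A7 | alternative 3 | tert-butyl{2-[(E)-1-(3,4-dimethoxyphenyl)prop-1-en-2-yl]-6-methoxyphenoxy}dimethylsilane | COc1cccc(/C(C)=C/c2ccc(OC)c(OC)c2)c1O[Si](C)(C)C(C)(C)C
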